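The route rests on disconnecting the C3′–C4′ bond of the side chain, the first CH2–CH2 bond beyond the C1′ acetate. Everything past it (C4′–C15′) is an unfunctionalised dodecyl group, and C3′ is a primary carbon remote from the quaternary ring carbon C5. The key step, a one-pot hydroboration/alkyl–alkyl Suzuki–Miyaura coupling, joins 1-dodecene (as B-dodecyl-9-BBN) to a primary bromide that already carries the complete acetonide-protected 4,5-dihydroxycyclopent-2-enone core and the C1′ acetate. The chain arrives saturated, so the ring C2=C3 enone never faces a hydrogenation. The bromide comes from one aldol reaction that sets C5 and C1′ on a cis-fused dioxolane cyclopentenone.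

Key step: step 4

Numbering used: ring C1 (C=O), C2=C3, C4 (CHOH), C5 (quaternary C–OH); side chain C1′ (CHOAc) to C15′. The target is (4S,5R,1′S), with the 4- and 5-hydroxyls cis and the side chain on the opposite ring face.

Assumption: enone 1, the (3aS,6aS) enantiomer of the isopropylidene-protected cis-4,5-dihydroxycyclopent-2-enone, is taken as a purchasable chiral building block.

Step 1
Reactants: 1 (3aS,6aS)-2,2-dimethyl-3a,6a-dihydro-4H-cyclopenta[d][1,3]dioxol-4-one; 2 3-[(tert-butyldimethylsilyl)oxy]propanal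
Product: 5 (1S)-3-[(tert-butyldimethylsilyl)oxy]-1-[(3aS,6aS)-2,2-dimethyl-4-oxo-4,6a-dihydro-3aH-cyclopenta[d][1,3]dioxol-3a-yl]propyl acetate, via lithium enolate 3 (not isolated), via lithium aldolate 4 (not isolated)
Conditions: LDA, THF, −78 °C; 2, −78 °C; then Ac2O, −78 → 0 °C
Reagents that add atoms: acetic anhydride CC(=O)OC(C)=O
Why: Directed lithium aldol addition with in situ O-acetylation of the aldolate, in which C5 can only accept the aldehyde anti to the C4–O bond because the dioxolane must stay cis-fused, a Zimmerman–Traxler chair with the aldehyde chain equatorial should favour the (1′S) carbinol (C5–O and C1′–O syn), and acetylation in the cold blocks retro-aldol.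

Step 2
Reactants: 5 the silyl ether acetate from step 1
Product: 6 (1S)-1-[(3aS,6aS)-2,2-dimethyl-4-oxo-4,6a-dihydro-3aH-cyclopenta[d][1,3]dioxol-3a-yl]-3-hydroxypropyl acetate
Conditions: HF·pyridine, pyridine, THF, 0 °C → rt
Reagents that add atoms: none
Why: Fluoride-driven cleavage of the primary TBS ether (Si–F bond formation) under buffered, weakly acidic conditions should spare the acetonide, the enone and the acetate, which has no base to promote a 1,3-acyl shift.

Step 3
Reactants: 6 the primary alcohol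
Product: 7 (1S)-3-bromo-1-[(3aS,6aS)-2,2-dimethyl-4-oxo-4,6a-dihydro-3aH-cyclopenta[d][1,3]dioxol-3a-yl]propyl acetate
Conditions: CBr4, PPh3, CH2Cl2, 0 °C
Reagents that add atoms: carbon tetrabromide BrC(Br)(Br)Br
Why: Appel bromination converts the unhindered primary alcohol into the bromide by SN2 displacement of the oxyphosphonium under neutral conditions that the acetonide, acetate and enone tolerate.

Step 4
Reactants: 7 the primary bromide; 8 1-dodecene
Product: 10 (1S)-1-[(3aS,6aS)-2,2-dimethyl-4-oxo-4,6a-dihydro-3aH-cyclopenta[d][1,3]dioxol-3a-yl]pentadecyl acetate, via B-dodecyl-9-BBN 9 (not isolated)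
Conditions: 8, 9-BBN, THF, 0 °C → rt; then 7, Pd(OAc)2 (4 mol%), PCy3 (8 mol%), K3PO4·H2O, THF, rt, degassed
Reagents that add atoms: none
Why: 1-Dodecene is hydroborated anti-Markovnikov by 9-BBN to 9; Pd(0)/PCy3 then adds oxidatively (SN2-type) to the primary C3′–Br bond of 7, the phosphate/hydroxide-activated borate of 9 transfers its primary dodecyl group to palladium, and reductive elimination forms the C3′–C4′ sp3–sp3 bond. The closest known reaction type is the room-temperature alkyl–alkyl Suzuki–Miyaura coupling of β-hydrogen-bearing primary alkyl bromides with B-alkyl-9-BBN reagents under Pd/trialkylphosphine catalysis. No ring is closed and no stereocentre is formed; C4, C5 and C1′ should pass through unchanged because C5 is quaternary and C1′ is acetylated, so neither enolisation, retro-aldol nor E1cB is available under K3PO4·H2O. The selectivity required is chemoselectivity for C3′–Br over the ring enone (C1=O, C2=C3), the acetate and the dioxolane, together with suppression of β-hydride elimination; it is secured by consuming the B–H reagent on the hydrocarbon partner before 7 is added, by the bulky electron-rich PCy3 ligand, and by the mild base at room temperature. Because the chain is delivered saturated, no hydrogenation has to distinguish a side-chain alkene from the cyclopentenone.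

Step 5
Reactants: 10 the acetonide-protected target
Product: 11 (1S)-1-[(1R,5S)-1,5-dihydroxy-2-oxocyclopent-3-en-1-yl]pentadecyl acetate
Conditions: TFA/H2O (9:1), 0 °C → rt
Reagents that add atoms: none
Why: Acid-catalysed hydrolysis of the isopropylidene acetal (oxocarbenium pathway) should release the cis-4,5-diol without touching the configuration at C4, C5 or C1′, a secondary acetate being stable to brief aqueous TFA.

Compound list
1 | (3aS,6aS)-2,2-dimethyl-3a,6a-dihydro-4H-cyclopenta[d][1,3]dioxol-4-one | CC1(C)O[C@H]2C=CC(=O)[C@H]2O1 | starting material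
2 | 3-[(tert-butyldimethylsilyl)oxy]propanal | CC(C)(C)[Si](C)(C)OCCC=O | starting material
3 | lithium (6aS)-2,2-dimethyl-6aH-cyclopenta[d][1,3]dioxol-4-olate (α′-enolate of 1) | CC1(C)O[C@H]2C=CC([O-])=C2O1.[Li+] | intermediate
4 | lithium (1S)-3-[(tert-butyldimethylsilyl)oxy]-1-[(3aS,6aS)-2,2-dimethyl-4-oxo-4,6a-dihydro-3aH-cyclopenta[d][1,3]dioxol-3a-yl]propan-1-olate | CC(C)(C)[Si](C)(C)OCC[C@H]([O-])[C@@]1(OC(C)(C)O2)C(=O)C=C[C@@H]12.[Li+] | intermediate
5 | (1S)-3-[(tert-butyldimethylsilyl)oxy]-1-[(3aS,6aS)-2,2-dimethyl-4-oxo-4,6a-dihydro-3aH-cyclopenta[d][1,3]dioxol-3a-yl]propyl acetate | CC(C)(C)[Si](C)(C)OCC[C@H](OC(C)=O)[C@@]1(OC(C)(C)O2)C(=O)C=C[C@@H]12 | intermediate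
6 | (1S)-1-[(3aS,6aS)-2,2-dimethyl-4-oxo-4,6a-dihydro-3aH-cyclopenta[d][1,3]dioxol-3a-yl]-3-hydroxypropyl acetate | OCC[C@H](OC(C)=O)[C@@]1(OC(C)(C)O2)C(=O)C=C[C@@H]12 | intermediate
7 | (1S)-3-bromo-1-[(3aS,6aS)-2,2-dimethyl-4-oxo-4,6a-dihydro-3aH-cyclopenta[d][1,3]dioxol-3a-yl]propyl acetate | BrCC[C@H](OC(C)=O)[C@@]1(OC(C)(C)O2)C(=O)C=C[C@@H]12 | intermediate
8 | 1-dodecene | CCCCCCCCCCC=C | starting material
9 | 9-dodecyl-9-borabicyclo[3.3.1]nonane (B-dodecyl-9-BBN) | CCCCCCCCCCCCB1C2CCCC1CCC2 | intermediate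
10 | (1S)-1-[(3aS,6aS)-2,2-dimethyl-4-oxo-4,6a-dihydro-3aH-cyclopenta[d][1,3]dioxol-3a-yl]pentadecyl acetate | CCCCCCCCCCCCCC[C@H](OC(C)=O)[C@@]1(OC(C)(C)O2)C(=O)C=C[C@@H]12 | intermediate
11 | (1S)-1-[(1R,5S)-1,5-dihydroxy-2-oxocyclopent-3-en-1-yl]pentadecyl acetate | CCCCCCCCCCCCCC[C@H](OC(C)=O)[C@@]1(O)C(=O)C=C[C@@H]1O | target

Total step count: 5. Longest linear sequence: 5 steps (1 → 5 → 6 → 7 → 10 → 11).

Steps most likely to fail

Step 4. Transmetalation may be slow, so that the alkylpalladium intermediate loses β-hydride or inserts into the ring enone, or the borane or phosphine adds in conjugate fashion at C3. The fallback makes the same C3′–C4′ bond before the aldol, where no enone is present; it sets out from lithium enolate 3 and comes back at 10. Dodecylmagnesium bromide is coupled with 2-(2-bromoethyl)-1,3-dioxolane under Li2CuCl4 catalysis (copper-catalysed Grignard alkylation, THF, −10 °C → rt) to give 2-tetradecyl-1,3-dioxolane F1. Aqueous HCl in THF then releases pentadecanal F2. Addition of F2 to enolate 3 at −78 °C should give the lithium (1S)-aldolate F3, which is acetylated in the flask with Ac2O as in step 1 to give 10, directly before step 5.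

Step 1. Facial selectivity at the aldehyde carbon (C1′) may be poor, or the aldolate may equilibrate by retro-aldol before it is acetylated. The fallback sets out from enolate 3 with aldehyde 2 and comes back at 5. The aldol mixture is quenched with aqueous NH4Cl and isolated as free alcohols, including the unwanted (3aS,6aS)-3a-{(1R)-3-[(tert-butyldimethylsilyl)oxy]-1-hydroxypropyl}-2,2-dimethyl-3a,6a-dihydro-4H-cyclopenta[d][1,3]dioxol-4-one F4. Dess–Martin oxidation converts both C1′ epimers into the single non-enolisable β-diketone (3aR,6aS)-3a-{3-[(tert-butyldimethylsilyl)oxy]propanoyl}-2,2-dimethyl-3a,6a-dihydro-4H-cyclopenta[d][1,3]dioxol-4-one F5. Chelation-controlled reduction with Zn(BH4)2 (Et2O, −78 °C) follows: zinc bridges the C5 ring oxygen and the side-chain carbonyl, and hydride enters past the planar C1 carbonyl. The conjugated, poorly chelating ring ketone should react more slowly. This should give the (1S)-alcohol (3aS,6aS)-3a-{(1S)-3-[(tert-butyldimethylsilyl)oxy]-1-hydroxypropyl}-2,2-dimethyl-3a,6a-dihydro-4H-cyclopenta[d][1,3]dioxol-4-one F6. Ac2O/DMAP/pyridine then gives 5.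

Step 5. The acid needed to open the dioxolane may also shift the acetyl group from O1′ to the freed O5 or O4 hydroxyl, or partly remove it. The fallback sets out from 10 and comes back at 11. Both groups are stripped on purpose with HCl in MeOH/H2O at 40 °C to give (4S,5S)-4,5-dihydroxy-5-[(1S)-1-hydroxypentadecyl]cyclopent-2-en-1-one F7. Phenylboronic acid (toluene, 4 Å sieves) should mask the rigid cis-4,5-diol selectively as (3aS,6aS)-3a-[(1S)-1-hydroxypentadecyl]-2-phenyl-3a,6a-dihydro-4H-cyclopenta[d][1,3,2]dioxaborol-4-one F8. Ac2O/pyridine/DMAP acetylates the remaining C1′ hydroxyl to give (1S)-1-[(3aR,6aS)-4-oxo-2-phenyl-4,6a-dihydro-3aH-cyclopenta[d][1,3,2]dioxaborol-3a-yl]pentadecyl acetate F9. Transesterification with pinacol in wet THF at rt, under neutral conditions, frees 11.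

Further compounds
F1 | step 4 | 2-tetradecyl-1,3-dioxolane | CCCCCCCCCCCCCCC1OCCO1
F2 | step 4 | pentadecanal | CCCCCCCCCCCCCCC=O
F3 | step 4 | lithium (1S)-1-[(3aS,6aS)-2,2-dimethyl-4-oxo-4,6a-dihydro-3aH-cyclopenta[d][1,3]dioxol-3a-yl]pentadecan-1-olate | CCCCCCCCCCCCCC[C@H]([O-])[C@@]1(OC(C)(C)O2)C(=O)C=C[C@@H]12.[Li+]
F4 | step 1 | (3aS,6aS)-3a-{(1R)-3-[(tert-butyldimethylsilyl)oxy]-1-hydroxypropyl}-2,2-dimethyl-3a,6a-dihydro-4H-cyclopenta[d][1,3]dioxol-4-one | CC(C)(C)[Si](C)(C)OCC[C@@H](O)[C@@]1(OC(C)(C)O2)C(=O)C=C[C@@H]12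
F5 | step 1 | (3aR,6aS)-3a-{3-[(tert-butyldimethylsilyl)oxy]propanoyl}-2,2-dimethyl-3a,6a-dihydro-4H-cyclopenta[d][1,3]dioxol-4-one | CC(C)(C)[Si](C)(C)OCCC(=O)[C@@]1(OC(C)(C)O2)C(=O)C=C[C@@H]12
F6 | step 1 | (3aS,6aS)-3a-{(1S)-3-[(tert-butyldimethylsilyl)oxy]-1-hydroxypropyl}-2,2-dimethyl-3a,6a-dihydro-4H-cyclopenta[d][1,3]dioxol-4-one | CC(C)(C)[Si](C)(C)OCC[C@H](O)[C@@]1(OC(C)(C)O2)C(=O)C=C[C@@H]12
F7 | step 5 | (4S,5S)-4,5-dihydroxy-5-[(1S)-1-hydroxypentadecyl]cyclopent-2-en-1-one | CCCCCCCCCCCCCC[C@H](O)[C@@]1(O)C(=O)C=C[C@@H]1O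
F8 | step 5 | (3aS,6aS)-3a-[(1S)-1-hydroxypentadecyl]-2-phenyl-3a,6a-dihydro-4H-cyclopenta[d][1,3,2]dioxaborol-4-one | CCCCCCCCCCCCCC[C@H](O)[C@@]1(OB(c3ccccc3)O2)C(=O)C=C[C@@H]12
F9 | step 5 | (1S)-1-[(3aR,6aS)-4-oxo-2-phenyl-4,6a-dihydro-3aH-cyclopenta[d][1,3,2]dioxaborol-3a-yl]pentadecyl acetate | CCCCCCCCCCCCCC[C@H](OC(C)=O)[C@@]1(OB(c3ccccc3)O2)C(=O)C=C[C@@H]12
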